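**Conventions.** TBS = tert-butyldimethylsilyl, PMB = 4-methoxybenzyl. Core locants C1–C11 are defined in the first section and used in all names.

## Analysis of the target

Target 44 is a cedrane-type sesquiterpenoid acid whose C5 hydroxyl is esterified with (Z)-16-hydroxyhexadec-9-enoic acid. The core is numbered C1 (CMe(CH2OH)), C2 (CH), C3 (CH2), C4 (quaternary), C5 (CH–O-acyl), C6=C7 (C7–CO2H), C8 (CH–CHO), C9, C10, C11 (CH). Ring A = C1/C2/C3/C4/C11 and ring B = C2/C3/C4/C5/C6/C7 form a bicyclo[3.2.1]octene with C3 as the one-carbon bridge, and ring C = C4/C8/C9/C10/C11 is fused across C4–C11. There are six stereocentres (C1, C2, C4, C5, C8, C11). H11 and the CH2OH of C1 lie on the C3 side of the C1–C11 bridge, while C10 and the C1 methyl lie under the C5–C6–C7 bridge. Ring C is therefore cis-fused to the seven-membered perimeter C4–C5–C6–C7–C2–C1–C11 but makes a strained, trans-fused diquinane with ring A. O5 is on the C3 face (anti to C4–C11), and the C8 formyl group is cis to C1 and C5 across ring C (H8 cis to H11). Sensitive groups are the aldehyde with its epimerisable C8 centre, the γ-acyloxy enoic acid, the Z-alkene, two primary alcohols, and two carboxyl-level groups of which only one may be freed. The hard points are the vicinal pair C1 (quaternary)/C11, the quaternary C4 shared by three rings, the strained fusion, and an O5 that sits on the face from which a hydride would attack C5. The strategy rests on the seven-membered perimeter: without the strap C3 it is a cyclohepta-1,4-diene (C2=C7, C4=C5) cis-fused to ring C, with C1 and C11 adjacent, which is the product pattern of a vinylcarbenoid–diene [4+3] annulation.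

## Retrosynthetic reasoning

44 is traced back through 43, 42, 41 and 40 by protecting-group and oxidation-level changes only. The two silyl ethers come off last, the allyl ester before that under neutral conditions, and the aldehyde is made from the C8 alcohol of 41 after the PMB ether of 40 is cleaved. This order keeps the epimerisable aldehyde away from every basic step and frees the C7 acid without hydrolysis, which the C5 ester would not survive.

The C5–O acyl bond of 40 is cut to alcohol 29 and acid 38. Cutting here makes the route convergent and keeps the Z-alkene chain out of the radical, palladium and oxidation chemistry of the core. The forward step has to acylate a hindered, axial secondary alcohol without touching its configuration.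

29 goes back to 27 through acid 28 by an ester exchange (methyl to allyl). The methyl ester is kept through the annulation, where it is best precedented. It is exchanged at 27, the last point at which no second ester is present.

O5 and the C6=C7 alkene of 27 are traced to epoxide 26, alkene 25, enol triflate 24 and ketone 22. A hydride reagent can reach the C5 carbonyl of 22 only from the C3 face, because C10 and the C1 methyl cover the other face, and that would put O5 on the wrong side. An oxygen atom delivered to C5=C6 from the same open face ends up where the target has it, and base-induced opening of the β,γ-epoxy ester then creates C6=C7 without breaking the C5–O bond.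

The C3–C2 bond of 22 is cut to give iodide 21. Homolysis at C3 gives a radical that is five atoms from C2, the β-carbon of the enoate, so a 5-exo closure forms ring A and ring B together. The C2 configuration is dictated by the tether.

The C3–C4 bond of 21 is cut through siloxycyclopropane 20 to the enol silane 19. The enol ether left by the annulation is the handle: methylene transfer to C4=C5 from the open face followed by electrophilic opening of the cyclopropanol ether places CH2I on C4 and returns the C5 ketone. This sets the quaternary C4 with C3 cis to H11.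

19 is cut at C6–C7 and C1–C11 to diazo ester 6 and siloxydiene 17, through the cis-divinylcyclopropane 18. This is the place to cut because both bonds, the seven-membered ring and the vicinal C1/C11 pair come from one stereospecific event, and the ester and the C5 oxygen land on the right carbons. The forward reaction must cyclopropanate the terminal enol-ether alkene with the two alkenyl groups cis and then rearrange through a boat.

6 goes back by diazo transfer to ester 5, which is cut at C2–C7 to alkenyl iodide 4, its alcohol 3 and alkyne 1. The Z geometry, which becomes the C1 configuration, is taken from an anti-carbomagnesiation and not from an olefination, so it is defined without ambiguity.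

17 comes from methyl ketone 16, which is cut at C4–C5 to enol triflate 14 and so to ketone 12. The C8 stereocentre of 12 is traced through 11 and diol 9 to hydroxy ester 8, made from keto ester 7 by asymmetric hydrogenation. The carbinol carbon of 8 is only a temporary carrier and becomes the triflate carbon.

Acid 38 is cut at its Z-alkene to aldehyde 32 (from 31 and the half ester 30) and phosphonium salt 35 (from 34 and bromo alcohol 33). A salt-free Wittig reaction is the most direct way to a Z-disubstituted alkene between two functionalised chains.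

## Alternatives that were turned down

Alternative 1: The bond cut is C4–C11, with ring C traced to a four-membered ring. Epoxy cyclobutanol A2 carries the C4–C5 epoxide on the cyclohexene ester and a 1-hydroxycyclobutyl group on C4. In the forward sense a Lewis acid opens the epoxide at tertiary C4 and the cyclobutane carbon C11 migrates from C8 to C4 anti to the departing oxygen. This gives spiro ketol A1 with the quaternary C4, the C8 ketone and O5.
- For it: the semipinacol shift is stereospecific, sets C4 and C5 together, and delivers O5 directly with the configuration of the epoxide. On this point it is stronger than the chosen route, which needs four steps from the C5 ketone to place O5.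
- Against it: A1 still lacks the C1–C2 bond. Ring A and the quaternary C1 would have to come from a late closure of the isopropenyl unit onto C2, for example by a hydrogen-atom-transfer radical cyclisation, which leaves the facial sense at C1 and the strained ring A/ring C fusion to substrate bias. C8 arrives as a ketone and needs a one-carbon homologation at an epimerisable centre. A2 itself needs a diastereoselective cyclobutanone addition and a face-selective epoxidation.
- In exchange the chosen strategy gives a stereospecific origin for the C1/C11 pair, has the C8 carbon at the right oxidation level from the start, and has the C7 ester and C5 oxygen in place after one step.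

Alternative 2: C4–C11, C8–C9 and C9–C10 are cut together, leading to the acyclic 1,6-enyne A4 (alkyne C8≡C4, alkene C11=C10, with C1 and C2 in the tether). A cobalt-mediated Pauson–Khand reaction would turn A4 into bicyclic enone A3, closing ring A and ring C in one operation with C9 entering as the carbonyl carbon.
- For it: three C–C bonds and two rings in one step is more than the chosen key step delivers. The reaction type is dependable for 1,6-enynes, and the C4=C8 enone is a handle for closing ring B by conjugate attack of C5 on C4.
- Against it: C9 is a methylene in the target, so the ketone must be erased. The C8 centre has to be set afterwards next to the new quaternary C4. The C11 configuration relative to C1/C2 rests on substrate control. A4, with a quaternary C1 next to the C2 stereocentre and an E-trisubstituted enoate, is a demanding acyclic target in itself.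
- In exchange the chosen strategy has no oxidation state to remove, brings C8 in from a catalytic hydrogenation, and makes the vicinal C1/C11 pair by a stereospecific rearrangement.

Alternative 3: Ring B is cut at C2–C7 and C4–C5, leaving cyclopentanone A6 (ring A with a carbonyl at C3) and methyl (E)-4-oxobut-2-enoate A7. With a zinc additive the enolate of A6 would add through C2 to A7, and the regenerated C4 enolate would close on the aldehyde to give the bicyclo[3.2.1]octanone ketol A5.
- For it: ring B, the quaternary C4 and four stereocentres appear in one step, and O5 is installed directly. The bridged core is reached faster than in the chosen route, so on convergence at ring B it is the stronger plan.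
- Against it: the C3 carbonyl is foreign to the target and must be reduced to CH2 at a bridging position next to the quaternary C4, beside an ester and a retro-aldol-prone ketol. The aldol closure is reversible and the O5 configuration it gives is not obviously the required one. Ring C is still open, so the strained ring A/ring C fusion would be made late by C8–C9 alkylation. C6–C7 still has to be desaturated.
- In exchange the chosen strategy keeps every carbon at an oxidation level the target uses and forms ring C before the strain is introduced.

Key step: step 12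

**Remarks on the chemistry (assumptions).**
- The sense of induction of Rh2(R-DOSP)4 (tetrakis[(R)-N-(4-dodecylbenzenesulfonyl)prolinato]dirhodium) on the 1,1-disubstituted siloxydiene is taken to be the one known for terminal alkenes with aryl- and vinyldiazoacetates, giving the carbenoid carbon R in 18. If it proves opposite, the mirror-image catalyst Rh2(S-DOSP)4 is used in the same step.
- C7 of 22–26 is drawn with its hydrogen on the C3 face. The C7 epimer would serve equally, since C7 becomes trigonal in step 19.

## Route

Step 1
Reactants: 1 prop-2-yn-1-ol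
Product: 3 (Z)-3-iodo-2-methylprop-2-en-1-ol, via vinylmagnesium alkoxide 2 (not isolated)
Conditions: MeMgBr (3 equiv), CuI (10 mol %), THF, −10 °C to rt; then iodine, THF, −78 to 0 °C
Reagents that add atoms: methylmagnesium bromide, C[Mg]Br; iodine, [I][I]
Why: Copper-catalysed anti-carbomagnesiation of the propargylic alkoxide (Duboudin reaction) puts CH3 on the internal carbon and magnesium on the terminus cis to CH2O; iodinolysis with retention gives the Z-iodide, which fixes the later cis relation of C7 and CH2O.

Step 2
Reactants: 3 (Z)-3-iodo-2-methylprop-2-en-1-ol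
Product: 4 (Z)-tert-butyl[(3-iodo-2-methylprop-2-en-1-yl)oxy]dimethylsilane
Conditions: TBSCl, imidazole, CH2Cl2, 0 °C to rt
Reagents that add atoms: tert-butyldimethylsilyl chloride, CC(C)(C)[Si](C)(C)Cl
Why: Standard silylation of a primary allylic alcohol; the alkenyl iodide is inert.

Step 3
Reactants: 4 (Z)-tert-butyl[(3-iodo-2-methylprop-2-en-1-yl)oxy]dimethylsilane
Product: 5 methyl (Z)-5-(TBS-oxy)-4-methylpent-3-enoate
Conditions: BrZnCH2CO2Me (preformed from BrCH2CO2Me and Zn, THF), Pd(PPh3)4 (5 mol %), THF/DMPU, 45 °C
Reagents that add atoms: methyl bromoacetate (used as its zinc reagent), COC(=O)CBr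
Why: Palladium-catalysed cross-coupling of a Reformatsky reagent with an alkenyl iodide (Negishi type); oxidative addition and reductive elimination at the alkenyl carbon go with retention, so CH2CO2Me ends up cis to CH2OTBS, and the non-basic zinc reagent leaves the β,γ-unsaturated ester out of conjugation.

Step 4
Reactants: 5 methyl (Z)-5-(TBS-oxy)-4-methylpent-3-enoate
Product: 6 methyl (Z)-5-(TBS-oxy)-2-diazo-4-methylpent-3-enoate
Conditions: 4-acetamidobenzenesulfonyl azide, DBU, MeCN, 0 °C
Reagents that add atoms: 4-acetamidobenzenesulfonyl azide, CC(=O)Nc1ccc(cc1)S(=O)(=O)N=[N+]=[N-]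
Why: Regitz-type diazo transfer to the α-carbon of the ester dienolate, the standard entry to vinyldiazoacetates; the C2=C1 geometry is untouched, and 6 is kept cold and used promptly because vinyldiazo esters close slowly to pyrazoles.

Step 5
Reactants: 7 ethyl 2-oxocyclopentane-1-carboxylate
Product: 8 ethyl (1S,2S)-2-hydroxycyclopentane-1-carboxylate
Conditions: H2 (100 atm), RuCl2[(S)-BINAP] (0.5 mol %), CH2Cl2, 50 °C
Reagents that add atoms: none
Why: Noyori hydrogenation with dynamic kinetic resolution: the keto ester enantiomers interconvert through the enol while the ruthenium–(S)-BINAP catalyst reduces one of them faster, giving the trans (1S,2S) hydroxy ester; this fixes C8 of the target.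

Step 6
Reactants: 8 ethyl (1S,2S)-2-hydroxycyclopentane-1-carboxylate
Product: 9 (1S,2R)-2-(hydroxymethyl)cyclopentan-1-ol
Conditions: LiAlH4, THF, 0 °C to rt
Reagents that add atoms: none
Why: Hydride reduction of the ester; the ring stereocentres are untouched (the descriptor at the former ester-bearing carbon changes only through priorities).

Step 7
Reactants: 9 (1S,2R)-2-(hydroxymethyl)cyclopentan-1-ol
Product: 11 (1S,2R)-2-(PMB-oxymethyl)cyclopentan-1-ol, via stannylene acetal 10 (not isolated)
Conditions: Bu2SnO, toluene, reflux (Dean–Stark); then PMBCl, Bu4NI, toluene, 90 °C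
Reagents that add atoms: 4-methoxybenzyl chloride, COc1ccc(CCl)cc1
Why: Dibutylstannylene acetals of primary/secondary diols are alkylated at the primary oxygen, so the PMB group goes on the CH2OH arm without protection of the secondary alcohol.

Step 8
Reactants: 11 (1S,2R)-2-(PMB-oxymethyl)cyclopentan-1-ol
Product: 12 (2R)-2-(PMB-oxymethyl)cyclopentan-1-one
Conditions: Dess–Martin periodinane, pyridine, CH2Cl2, 0 °C to rt
Reagents that add atoms: none
Why: Dess–Martin oxidation under pyridine buffer is neutral enough to leave the α-stereocentre (C8) of the β-alkoxy ketone intact.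

Step 9
Reactants: 12 (2R)-2-(PMB-oxymethyl)cyclopentan-1-one
Product: 14 (5R)-5-(PMB-oxymethyl)cyclopent-1-en-1-yl trifluoromethanesulfonate, via lithium enolate 13 (not isolated)
Conditions: LiN(iPr)2 (1.1 equiv), THF, −78 °C (12 added to the base); then PhNTf2, −78 to 0 °C
Reagents that add atoms: N-phenylbis(trifluoromethanesulfonimide), O=S(=O)(N(c1ccccc1)S(=O)(=O)C(F)(F)F)C(F)(F)F
Why: Kinetic deprotonation by the hindered amide takes the unsubstituted α-CH2 (C11), not the tertiary C8–H, and O-triflation of 13 fixes the C4=C11 double bond; inverse addition at −78 °C avoids proton exchange that would racemise C8.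

Step 10
Reactants: 14 (5R)-5-(PMB-oxymethyl)cyclopent-1-en-1-yl trifluoromethanesulfonate
Product: 16 1-[(5S)-5-(PMB-oxymethyl)cyclopent-1-en-1-yl]ethan-1-one, via ethoxydiene 15 (not isolated)
Conditions: tributyl(1-ethoxyvinyl)stannane, Pd(PPh3)4 (5 mol %), LiCl, THF, 65 °C; then 1 M HCl, THF, rt
Reagents that add atoms: tributyl(1-ethoxyvinyl)stannane, CCCC[Sn](CCCC)(CCCC)C(=C)OCC; water, O
Why: Stille coupling of an enol triflate (chloride assists transmetalation) brings in C5 and C6 as the 1-ethoxyvinyl group, and mild acid hydrolysis of enol ether 15 gives the methyl ketone without moving the ring alkene.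

Step 11
Reactants: 16 1-[(5S)-5-(PMB-oxymethyl)cyclopent-1-en-1-yl]ethan-1-one
Product: 17 tert-butyl({1-[(5S)-5-(PMB-oxymethyl)cyclopent-1-en-1-yl]ethenyl}oxy)dimethylsilane
Conditions: TBSOTf, Et3N, CH2Cl2, −78 to 0 °C
Reagents that add atoms: tert-butyldimethylsilyl trifluoromethanesulfonate, CC(C)(C)[Si](C)(C)OS(=O)(=O)C(F)(F)F
Why: Soft enolisation (silyl triflate on the carbonyl, amine removes a methyl proton) gives the cross-conjugated 2-silyloxydiene; C8–H is not acidified by the carbonyl and is not touched.

Step 12
Reactants: 6 methyl (Z)-5-(TBS-oxy)-2-diazo-4-methylpent-3-enoate; 17 tert-butyl({1-[(5S)-5-(PMB-oxymethyl)cyclopent-1-en-1-yl]ethenyl}oxy)dimethylsilane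
Product: 19 hydroazulene dienyl ester with C4=C5 enol silane, via cis-divinylcyclopropane 18 (not isolated)
Conditions: Rh2(R-DOSP)4 (1 mol %), hexanes, −40 °C to rt, slow addition of 6 (1.5 equiv); then toluene, 80 °C
Reagents that add atoms: none
Why: The dirhodium catalyst decomposes 6 to a donor–acceptor vinylcarbenoid, which adds in a concerted, asynchronous [2+1] fashion to the terminal alkene of 17 (C6=C5) and closes the three-membered ring C7–C6–C5 of 18 with the alkenyl groups on C7 and C5 cis, as such carbenoids place the donor group syn to the alkene substituent. On warming, 18 undergoes the [3,3]-sigmatropic divinylcyclopropane (Cope) rearrangement through a boat transition state, which breaks C7–C5, forms C1–C11 and so closes the seven-membered ring; the overall process is the known dirhodium-catalysed formal [4+3] cycloaddition of vinyldiazoacetates with 2-silyloxydienes. The C5 silyloxy group weakens the C5–C7 bond and speeds the rearrangement, and it survives as the C4=C5 enol ether while the ester ends on C7. C1 and C11 are set relative to each other by the boat geometry: the E-methyl of the carbenoid ends cis to C10 and the Z-CH2OTBS cis to H11. Their sense relative to the resident C8 centre follows from the cyclopropane configuration (C7 R, C5 S), which is set by the chiral carboxylate ligands because C8 is too remote from the reacting alkene to exert control. The step needs site selectivity for the terminal enol ether over the ring alkene and over the benzylic C–H bonds of the PMB ether, which the high nucleophilicity and low steric demand of the 1,1-disubstituted silyl enol ether should secure. The Z substituent on the vinyl terminus and the C8 arm on the inner side of the boat both slow the Cope step, which is why the mixture is heated once the diazo compound is consumed.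

Step 13
Reactants: 19 hydroazulene dienyl ester with C4=C5 enol silane
Product: 20 siloxycyclopropane with C3 bridging C4 and C5 on the H11 face
Conditions: Et2Zn (3 equiv), CH2I2 (6 equiv), CH2Cl2, 0 °C to rt
Reagents that add atoms: diiodomethane, C(I)I
Why: Furukawa–Simmons–Smith cyclopropanation; the electrophilic zinc carbenoid selects the electron-rich enol ether over the enoate and attacks from the face of H11 and H8, away from the quaternary C1 and the C8 arm, which sets C4 with C3 cis to H11.

Step 14
Reactants: 20 siloxycyclopropane with C3 bridging C4 and C5 on the H11 face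
Product: 21 C4 iodomethyl C5 ketone (C2=C7 enoate retained)
Conditions: N-iodosuccinimide (1.2 equiv), CH2Cl2, 0 °C to rt, dark
Reagents that add atoms: N-iodosuccinimide, O=C1CCC(=O)N1I
Why: Electrophilic ring opening of a cyclopropanol silyl ether: iodonium attacks the least substituted carbon C3, the C3–C5 bond breaks and the ketone is released; no β-hydrogen is available on C4, so the β-iodo ketone cannot eliminate and the C4 configuration is kept.

Step 15
Reactants: 21 C4 iodomethyl C5 ketone (C2=C7 enoate retained)
Product: 22 tricyclic keto ester (C3 joined to C2; C7–H)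
Conditions: Bu3SnH (1.3 equiv), AIBN (0.2 equiv), benzene (0.005 M), 80 °C, syringe-pump addition
Reagents that add atoms: none
Why: 5-exo-trig Giese-type cyclisation of the nucleophilic neopentyl radical at C3 onto C2, the β-carbon of the enoate, closes ring A and ring B; the tether from C4 allows attack only on the face of C2 that carries C3, which fixes C2, and the ester-stabilised C7 radical takes hydrogen from the stannane on the open C3 face.

Step 16
Reactants: 22 tricyclic keto ester (C3 joined to C2; C7–H)
Product: 24 C5 enol triflate (C5=C6), via potassium enolate 23 (not isolated)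
Conditions: KN(SiMe3)2 (1.2 equiv), THF, −78 °C; then PhNTf2, −78 to 0 °C
Reagents that add atoms: N-phenylbis(trifluoromethanesulfonimide), O=S(=O)(N(c1ccccc1)S(=O)(=O)C(F)(F)F)C(F)(F)F
Why: The ketone can enolise only towards C6 (C4 is quaternary) and its α-protons are far more acidic than the ester α-proton at C7; O-triflation of 23 gives the C5=C6 enol triflate.

Step 17
Reactants: 24 C5 enol triflate (C5=C6)
Product: 25 tricyclic alkene with C5=C6 and C7H–CO2Me
Conditions: Pd(OAc)2 (5 mol %), PPh3 (10 mol %), HCO2H, Bu3N, DMF, 60 °C
Reagents that add atoms: none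
Why: Palladium-catalysed formate reduction of an enol triflate (oxidative addition, formate exchange, decarboxylation, reductive elimination) replaces OTf by H; the weakly basic medium should leave the alkene out of conjugation with the ester.

Step 18
Reactants: 25 tricyclic alkene with C5=C6 and C7H–CO2Me
Product: 26 5,6-epoxide with oxygen on the C3 face
Conditions: dimethyldioxirane, acetone, 0 °C
Reagents that add atoms: dimethyldioxirane, CC1(C)OO1
Why: Epoxidation of the only alkene from the face of the one-carbon bridge, since the other face is covered by C10 and the C1 methyl under the C5–C6–C7 bridge; this puts oxygen on C5 with the configuration of the target.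

Step 19
Reactants: 26 5,6-epoxide with oxygen on the C3 face
Product: 27 hydroxy enoate (C5–OH on the C3 face; C6=C7–CO2Me)
Conditions: DBU (1.5 equiv), toluene, rt to 50 °C
Reagents that add atoms: none
Why: E1cB opening of a β,γ-epoxy ester: deprotonation at C7 and loss of the C6–O bond give the γ-hydroxy enoate; the C5–O bond is not broken, so O5 keeps its configuration, and butenolide formation is excluded because C5 and the ester are trans on the ring alkene.

Step 20
Reactants: 27 hydroxy enoate (C5–OH on the C3 face; C6=C7–CO2Me)
Product: 28 hydroxy acid (C7–CO2H)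
Conditions: LiOH, THF/MeOH/H2O, 40 °C; then 1 M HCl, 0 °C, to pH 4
Reagents that add atoms: lithium hydroxide, [Li+].[OH-]
Why: Saponification of the methyl ester at the last point where it is the only ester; it could not be removed later beside the C5 ester.

Step 21
Reactants: 28 hydroxy acid (C7–CO2H)
Product: 29 allyl ester with free C5–OH
Conditions: allyl bromide, KHCO3, DMF, rt
Reagents that add atoms: allyl bromide, C=CCBr
Why: O-alkylation of the carboxylate, which under bicarbonate conditions is far more nucleophilic than the hindered C5 hydroxyl.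

Step 22
Reactants: 30 9-methoxy-9-oxononanoic acid (monomethyl azelate)
Product: 31 methyl 9-hydroxynonanoate
Conditions: BH3·SMe2, THF, 0 °C to rt; MeOH quench
Reagents that add atoms: none
Why: Borane reduces the free carboxylic acid through its acyloxyborane much faster than the methyl ester.

Step 23
Reactants: 31 methyl 9-hydroxynonanoate
Product: 32 methyl 9-oxononanoate
Conditions: Dess–Martin periodinane, CH2Cl2, 0 °C to rt
Reagents that add atoms: none
Why: Dess–Martin oxidation stops at the aldehyde and tolerates the ester.

Step 24
Reactants: 33 7-bromoheptan-1-ol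
Product: 34 [(7-bromoheptyl)oxy](tert-butyl)dimethylsilane
Conditions: TBSCl, imidazole, DMF, rt
Reagents that add atoms: tert-butyldimethylsilyl chloride, CC(C)(C)[Si](C)(C)Cl
Why: Standard silylation of a primary alcohol.

Step 25
Reactants: 34 [(7-bromoheptyl)oxy](tert-butyl)dimethylsilane
Product: 35 [7-(TBS-oxy)heptyl]triphenylphosphonium bromide
Conditions: PPh3, MeCN, reflux
Reagents that add atoms: triphenylphosphine, c1ccc(cc1)P(c1ccccc1)c1ccccc1
Why: SN2 quaternisation of triphenylphosphine by a primary bromide.

Step 26
Reactants: 35 [7-(TBS-oxy)heptyl]triphenylphosphonium bromide; 32 methyl 9-oxononanoate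
Product: 37 methyl (Z)-16-(TBS-oxy)hexadec-9-enoate, via phosphorus ylide 36 (not isolated)
Conditions: NaN(SiMe3)2, THF, −78 °C; then 32, −78 °C to rt
Reagents that add atoms: none
Why: Wittig reaction of a non-stabilised ylide under salt-free conditions gives the Z-alkene through the kinetically favoured cis-oxaphosphetane; the ylide attacks the aldehyde, not the ester.

Step 27
Reactants: 37 methyl (Z)-16-(TBS-oxy)hexadec-9-enoate
Product: 38 (Z)-16-(TBS-oxy)hexadec-9-enoic acid
Conditions: LiOH, THF/H2O, rt; then 1 M HCl, 0 °C, to pH 4
Reagents that add atoms: lithium hydroxide, [Li+].[OH-]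
Why: Saponification; the primary silyl ether and the Z-alkene are stable to aqueous hydroxide and to brief cold acidification.

Step 28
Reactants: 29 allyl ester with free C5–OH; 38 (Z)-16-(TBS-oxy)hexadec-9-enoic acid
Product: 40 C5 ester of 29 with acid 38, via mixed anhydride 39 (not isolated)
Conditions: 2,4,6-trichlorobenzoyl chloride, Et3N, THF, rt; then 29, DMAP, toluene, rt to 50 °C
Reagents that add atoms: none
Why: Yamaguchi esterification: DMAP attacks mixed anhydride 39 at the unhindered aliphatic carbonyl and the acylpyridinium ion acylates the hindered secondary C5 hydroxyl; the C5–O bond, and so the C5 configuration, is not touched.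

Step 29
Reactants: 40 C5 ester of 29 with acid 38
Product: 41 C8 hydroxymethyl compound (PMB removed)
Conditions: DDQ, CH2Cl2/pH 7 buffer, 0 °C
Reagents that add atoms: none
Why: Oxidative cleavage of the PMB ether by electron transfer to DDQ; silyl ethers, the allyl ester and both alkenes are inert.

Step 30
Reactants: 41 C8 hydroxymethyl compound (PMB removed)
Product: 42 C8 aldehyde
Conditions: Dess–Martin periodinane, pyridine, CH2Cl2, 0 °C
Reagents that add atoms: none
Why: Dess–Martin oxidation of the primary alcohol under pyridine buffer should give the aldehyde without epimerising C8.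

Step 31
Reactants: 42 C8 aldehyde
Product: 43 C7 acid with both TBS ethers in place
Conditions: Pd(PPh3)4 (5 mol %), PhSiH3 (2 equiv), CH2Cl2, rt
Reagents that add atoms: none
Why: Zerovalent palladium ionises the allyl ester to a π-allyl complex and the silane transfers hydride to it, under neutral conditions that the aldehyde and the C5 ester tolerate; the ring allylic ester should not ionise because palladium would have to approach C5 from the blocked face under the bridge.

Step 32
Reactants: 43 C7 acid with both TBS ethers in place
Product: 44 target CNP0148862.1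
Conditions: HF·pyridine, pyridine, THF, 0 °C to rt
Reagents that add atoms: none
Why: Fluoride cleavage of both primary silyl ethers in a buffered medium that is not basic enough to epimerise C8 or cleave the C5 ester.

## Compound list

1 | prop-2-yn-1-ol | C#CCO | starting material
2 | bromomagnesium (Z)-3-(bromomagnesio)-2-methylprop-2-en-1-olate | Br[Mg]/C=C(/C)CO[Mg]Br | intermediate
3 | (Z)-3-iodo-2-methylprop-2-en-1-ol | I/C=C(/C)CO | intermediate
4 | (Z)-tert-butyl[(3-iodo-2-methylprop-2-en-1-yl)oxy]dimethylsilane | I/C=C(/C)CO[Si](C)(C)C(C)(C)C | intermediate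
5 | methyl (Z)-5-(TBS-oxy)-4-methylpent-3-enoate | COC(=O)C/C=C(/C)CO[Si](C)(C)C(C)(C)C | intermediate
6 | methyl (Z)-5-(TBS-oxy)-2-diazo-4-methylpent-3-enoate | COC(=O)C(=[N+]=[N-])/C=C(/C)CO[Si](C)(C)C(C)(C)C | intermediate
7 | ethyl 2-oxocyclopentane-1-carboxylate | CCOC(=O)C1CCCC1=O | starting material
8 | ethyl (1S,2S)-2-hydroxycyclopentane-1-carboxylate | O[C@H]1CCC[C@@H]1C(=O)OCC | intermediate
9 | (1S,2R)-2-(hydroxymethyl)cyclopentan-1-ol | O[C@H]1CCC[C@@H]1CO | intermediate
10 | dibutylstannylene acetal of 9 (trans-fused 1,3,2-dioxastanninane) | CCCC[Sn]1(CCCC)OC[C@H]2CCC[C@@H]2O1 | intermediate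
11 | (1S,2R)-2-{[(4-methoxyphenyl)methoxy]methyl}cyclopentan-1-ol | O[C@H]1CCC[C@@H]1COCc1ccc(OC)cc1 | intermediate
12 | (2R)-2-{[(4-methoxyphenyl)methoxy]methyl}cyclopentan-1-one | O=C1CCC[C@@H]1COCc1ccc(OC)cc1 | intermediate
13 | lithium (5R)-5-{[(4-methoxyphenyl)methoxy]methyl}cyclopent-1-en-1-olate | [Li]OC1=CCC[C@@H]1COCc1ccc(OC)cc1 | intermediate
14 | (5R)-5-{[(4-methoxyphenyl)methoxy]methyl}cyclopent-1-en-1-yl trifluoromethanesulfonate | FC(F)(F)S(=O)(=O)OC1=CCC[C@@H]1COCc1ccc(OC)cc1 | intermediate
15 | 1-({[(1S)-2-(1-ethoxyethenyl)cyclopent-2-en-1-yl]methoxy}methyl)-4-methoxybenzene | CCOC(=C)C1=CCC[C@@H]1COCc1ccc(OC)cc1 | intermediate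
16 | 1-[(5S)-5-{[(4-methoxyphenyl)methoxy]methyl}cyclopent-1-en-1-yl]ethan-1-one | CC(=O)C1=CCC[C@@H]1COCc1ccc(OC)cc1 | intermediate
17 | tert-butyl({1-[(5S)-5-{[(4-methoxyphenyl)methoxy]methyl}cyclopent-1-en-1-yl]ethenyl}oxy)dimethylsilane | C=C(O[Si](C)(C)C(C)(C)C)C1=CCC[C@@H]1COCc1ccc(OC)cc1 | intermediate
18 | methyl (1R,2S)-2-(TBS-oxy)-1-[(Z)-3-(TBS-oxy)-2-methylprop-1-en-1-yl]-2-[(5S)-5-(PMB-oxymethyl)cyclopent-1-en-1-yl]cyclopropane-1-carboxylate (alkenyl groups cis) | COC(=O)[C@@]1(/C=C(/C)CO[Si](C)(C)C(C)(C)C)C[C@]1(O[Si](C)(C)C(C)(C)C)C1=CCC[C@@H]1COCc1ccc(OC)cc1 | intermediate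
19 | hydroazulene dienyl ester: C1 with CH3 and CH2OTBS; C2=C7 with CO2Me on C7; C6H2; C4=C5 TBS enol ether; C8 with CH2OPMB; H8 cis to H11; CH2OTBS cis to H11 | C[C@@]1(CO[Si](C)(C)C(C)(C)C)C=C(C(=O)OC)CC(O[Si](C)(C)C(C)(C)C)=C2[C@@H](COCc3ccc(OC)cc3)CC[C@@H]12 | intermediate
20 | siloxycyclopropane: 19 with CH2 (C3) bridging C4 and C5 on the H11 face | C[C@@]1(CO[Si](C)(C)C(C)(C)C)C=C(C(=O)OC)C[C@]3(O[Si](C)(C)C(C)(C)C)C[C@]23[C@@H](COCc4ccc(OC)cc4)CC[C@@H]12 | intermediate
21 | iodomethyl ketone: C4 quaternary with CH2I (C3) cis to H11; C5 ketone; C2=C7 enoate | C[C@@]1(CO[Si](C)(C)C(C)(C)C)C=C(C(=O)OC)CC(=O)[C@@]2(CI)[C@@H](COCc3ccc(OC)cc3)CC[C@@H]12 | intermediate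
22 | tricyclic keto ester: C3 joined to C2; C5 ketone; C6H2; C7H–CO2Me with H7 on the C3 face | C[C@@]1(CO[Si](C)(C)C(C)(C)C)[C@@H]2C[C@]3(C(=O)C[C@@H]2C(=O)OC)[C@@H](COCc4ccc(OC)cc4)CC[C@@H]13 | intermediate
23 | potassium C5=C6 enolate of 22 | C[C@@]1(CO[Si](C)(C)C(C)(C)C)[C@@H]2C[C@]3(C(O[K])=C[C@@H]2C(=O)OC)[C@@H](COCc4ccc(OC)cc4)CC[C@@H]13 | intermediate
24 | C5 enol triflate of 22 (C5=C6) | C[C@@]1(CO[Si](C)(C)C(C)(C)C)[C@@H]2C[C@]3(C(OS(=O)(=O)C(F)(F)F)=C[C@@H]2C(=O)OC)[C@@H](COCc4ccc(OC)cc4)CC[C@@H]13 | intermediate
25 | tricyclic alkene: C5=C6; C7H–CO2Me | C[C@@]1(CO[Si](C)(C)C(C)(C)C)[C@@H]2C[C@]3(C=C[C@@H]2C(=O)OC)[C@@H](COCc4ccc(OC)cc4)CC[C@@H]13 | intermediate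
26 | 5,6-epoxide of 25 with oxygen on the C3 face | C[C@@]1(CO[Si](C)(C)C(C)(C)C)[C@@H]2C[C@]3([C@H]4O[C@H]4[C@@H]2C(=O)OC)[C@@H](COCc5ccc(OC)cc5)CC[C@@H]13 | intermediate
27 | hydroxy enoate: C5–OH on the C3 face; C6=C7–CO2Me | C[C@@]1(CO[Si](C)(C)C(C)(C)C)[C@@H]2C[C@]3([C@@H](O)C=C2C(=O)OC)[C@@H](COCc4ccc(OC)cc4)CC[C@@H]13 | intermediate
28 | hydroxy acid: C7–CO2H; C5–OH | C[C@@]1(CO[Si](C)(C)C(C)(C)C)[C@@H]2C[C@]3([C@@H](O)C=C2C(=O)O)[C@@H](COCc4ccc(OC)cc4)CC[C@@H]13 | intermediate
29 | allyl ester of 28 with free C5–OH | C[C@@]1(CO[Si](C)(C)C(C)(C)C)[C@@H]2C[C@]3([C@@H](O)C=C2C(=O)OCC=C)[C@@H](COCc4ccc(OC)cc4)CC[C@@H]13 | intermediate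
30 | 9-methoxy-9-oxononanoic acid (monomethyl azelate) | COC(=O)CCCCCCCC(=O)O | starting material
31 | methyl 9-hydroxynonanoate | COC(=O)CCCCCCCCO | intermediate
32 | methyl 9-oxononanoate | COC(=O)CCCCCCCC=O | intermediate
33 | 7-bromoheptan-1-ol | OCCCCCCCBr | starting material
34 | [(7-bromoheptyl)oxy](tert-butyl)dimethylsilane | CC(C)(C)[Si](C)(C)OCCCCCCCBr | intermediate
35 | [7-(TBS-oxy)heptyl]triphenylphosphonium bromide | CC(C)(C)[Si](C)(C)OCCCCCCC[P+](c1ccccc1)(c1ccccc1)c1ccccc1.[Br-] | intermediate
36 | [7-(TBS-oxy)heptylidene]triphenylphosphorane | CC(C)(C)[Si](C)(C)OCCCCCCC=P(c1ccccc1)(c1ccccc1)c1ccccc1 | intermediate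
37 | methyl (Z)-16-(TBS-oxy)hexadec-9-enoate | COC(=O)CCCCCCC/C=C\CCCCCCO[Si](C)(C)C(C)(C)C | intermediate
38 | (Z)-16-(TBS-oxy)hexadec-9-enoic acid | OC(=O)CCCCCCC/C=C\CCCCCCO[Si](C)(C)C(C)(C)C | intermediate
39 | (Z)-16-(TBS-oxy)hexadec-9-enoic 2,4,6-trichlorobenzoic anhydride | CC(C)(C)[Si](C)(C)OCCCCCC/C=C\CCCCCCCC(=O)OC(=O)c1c(Cl)cc(Cl)cc1Cl | intermediate
40 | C5 (Z)-16-(TBS-oxy)hexadec-9-enoate of 29 | C[C@@]1(CO[Si](C)(C)C(C)(C)C)[C@@H]2C[C@]3([C@@H](OC(=O)CCCCCCC/C=C\CCCCCCO[Si](C)(C)C(C)(C)C)C=C2C(=O)OCC=C)[C@@H](COCc4ccc(OC)cc4)CC[C@@H]13 | intermediate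
41 | C8 hydroxymethyl compound (PMB removed from 40) | C[C@@]1(CO[Si](C)(C)C(C)(C)C)[C@@H]2C[C@]3([C@@H](OC(=O)CCCCCCC/C=C\CCCCCCO[Si](C)(C)C(C)(C)C)C=C2C(=O)OCC=C)[C@@H](CO)CC[C@@H]13 | intermediate
42 | C8 aldehyde; allyl ester; two TBS ethers | C[C@@]1(CO[Si](C)(C)C(C)(C)C)[C@@H]2C[C@]3([C@@H](OC(=O)CCCCCCC/C=C\CCCCCCO[Si](C)(C)C(C)(C)C)C=C2C(=O)OCC=C)[C@@H](C=O)CC[C@@H]13 | intermediate
43 | C7 acid; C8 aldehyde; two TBS ethers | C[C@@]1(CO[Si](C)(C)C(C)(C)C)[C@@H]2C[C@]3([C@@H](OC(=O)CCCCCCC/C=C\CCCCCCO[Si](C)(C)C(C)(C)C)C=C2C(=O)O)[C@@H](C=O)CC[C@@H]13 | intermediate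
44 | CNP0148862.1: C5 (Z)-16-hydroxyhexadec-9-enoate of the C7 acid, C8 aldehyde, C1 hydroxymethyl core | C[C@@]1(CO)[C@@H]2C[C@]3([C@@H](OC(=O)CCCCCCC/C=C\CCCCCCO)C=C2C(=O)O)[C@@H](C=O)CC[C@@H]13 | target

## Step count and least certain steps

Total: 32 steps. Longest linear sequence: 22 steps (7 to 44 through steps 5–21 and 28–32).

Step 12 (key step). The likely failure is stalling or stereochemical leakage at the cyclopropane stage. The required diastereomer of 18 has to rearrange with the C8 arm and the Z-CH2OTBS group on the inside of the boat, so the Cope step is slowed. Reversible zwitterionic opening of the donor–acceptor cyclopropane can then scramble the C5/C7 relationship. Carbenoid insertion into the benzylic C–H bonds of the PMB ether and loss of diastereoselectivity in the cyclopropanation of a 1,1-disubstituted alkene are further leaks. Fallback (sets out from 5 and 16, returns at 19): 5 is deprotonated with LiN(iPr)2 and brominated at C7 with CBr4 to give methyl (Z)-2-bromo-5-(TBS-oxy)-4-methylpent-3-enoate F1. 16 is deprotonated at its methyl group (LiN(iPr)2, −78 °C) and alkylated with F1 to give the 1,4-keto ester F2, which forms C6–C7. F2 is then closed by intramolecular vinylogous Michael addition of C1 onto C11 (KN(SiMe3)2, THF) and silylated in the same flask with TBSOTf to return 19. The same two bonds are made by ionic steps, but the C1/C11 relationship would then rest on the folding of a seven-membered transition state and would have to be checked.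

Step 15. The likely failure is competition between ring closure and other fates of the C3 radical: 1,2-acyl migration through attack on the C5 carbonyl (ring enlargement) and premature reduction by the stannane. Closure has to build the strained trans-type fusion of ring A with ring C, which slows the 5-exo step. Fallback (from 21 to 22): KOtBu in THF deprotonates C6, and the extended enolate alkylates through C2, the only position that gives an unstrained ring size, to give tricyclic enone F3 with C6=C7. Conjugate reduction with [(Ph3P)CuH]6 returns 22.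

Step 14. The likely failure is ring opening at the wrong cyclopropane bond (C4–C5, which enlarges the ring) or sluggish reaction of the bulky silyl ether, since the regiochemistry depends on iodonium reaching the CH2 corner next to a quaternary carbon. Fallback (from 19 to 21, bypassing 20): Mukaiyama hydroxymethylation of the enol silane with aqueous formaldehyde and Sc(OTf)3 gives the C4 hydroxymethyl ketone F4, from the same open face. Iodine, PPh3 and imidazole in warm toluene convert F4 into 21.

Step 9. The likely failure is loss of regiocontrol in the deprotonation and partial racemisation of C8 by proton exchange, because the β-alkoxy group acidifies C8–H and cyclopentanones discriminate less well than cyclohexanones. Fallback (from 12 to 16, bypassing 14 and 15): condensation with 2,4,6-triisopropylbenzenesulfonohydrazide gives hydrazone F5. Two equivalents of butyllithium followed by N-methoxy-N-methylacetamide (Shapiro reaction with acylation) give 16 directly, with the double bond placed by syn-deprotonation on the unsubstituted side.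

## Further compounds

F1 | step 12 | methyl (Z)-2-bromo-5-(TBS-oxy)-4-methylpent-3-enoate (racemic at C2) | COC(=O)C(Br)/C=C(/C)CO[Si](C)(C)C(C)(C)C
F2 | step 12 | methyl 2-[(Z)-3-(TBS-oxy)-2-methylprop-1-en-1-yl]-4-[(5S)-5-(PMB-oxymethyl)cyclopent-1-en-1-yl]-4-oxobutanoate (both epimers at the ester α-carbon) | COC(=O)C(/C=C(/C)CO[Si](C)(C)C(C)(C)C)CC(=O)C1=CCC[C@@H]1COCc1ccc(OC)cc1
F3 | step 15 | tricyclic enone: C5 ketone; C6=C7–CO2Me; C3 joined to C2 | C[C@@]1(CO[Si](C)(C)C(C)(C)C)[C@@H]2C[C@]3(C(=O)C=C2C(=O)OC)[C@@H](COCc4ccc(OC)cc4)CC[C@@H]13
F4 | step 14 | C4 hydroxymethyl C5 ketone (CH2OH cis to H11) | C[C@@]1(CO[Si](C)(C)C(C)(C)C)C=C(C(=O)OC)CC(=O)[C@@]2(CO)[C@@H](COCc3ccc(OC)cc3)CC[C@@H]12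
F5 | step 9 | 2,4,6-triisopropylbenzenesulfonyl hydrazone of 12 (N–N syn to the unsubstituted CH2) | CC(C)c1cc(C(C)C)c(c(C(C)C)c1)S(=O)(=O)N/N=C1\CCC[C@@H]1COCc1ccc(OC)cc1
A1 | alternative 1 | spiro[4.5]decenone with C5 alcohol and C8 ketone | COC(=O)C1=CC[C@]2([C@@H](O)C1)C(=O)CC[C@H]2C(=C)CO[Si](C)(C)C(C)(C)C
A2 | alternative 1 | epoxy cyclobutanol: C4–C5 epoxide; 1-hydroxycyclobutyl on C4 | COC(=O)C1=CC[C@]2(O[C@H]2C1)[C@]1(O)CC[C@H]1C(=C)CO[Si](C)(C)C(C)(C)C
A3 | alternative 2 | bicyclo[3.3.0]octenone with C4=C8 and C9 ketone | C[C@@]1(CO[Si](C)(C)C(C)(C)C)[C@@H](/C(C(=O)OC)=C\COCOC)CC2=C(COCc3ccc(OC)cc3)C(=O)C[C@@H]12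
A4 | alternative 2 | 1,6-enyne: alkyne C8≡C4; alkene C11=C10 | C=C[C@](C)(CO[Si](C)(C)C(C)(C)C)[C@H](CC#CCOCc1ccc(OC)cc1)/C(C(=O)OC)=C\COCOC
A5 | alternative 3 | bicyclo[3.2.1]octanone ketol ester | C[C@@]1(CO[Si](C)(C)C(C)(C)C)[C@@H]2C(=O)[C@]([C@@H](O)C[C@H]2C(=O)OC)(CC(OC)OC)[C@H]1CCOCc1ccc(OC)cc1
A6 | alternative 3 | ring A cyclopentanone with C3 carbonyl | C[C@@]1(CO[Si](C)(C)C(C)(C)C)CC(=O)[C@H](CC(OC)OC)[C@H]1CCOCc1ccc(OC)cc1
A7 | alternative 3 | methyl (E)-4-oxobut-2-enoate | COC(=O)/C=C/C=O
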